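**Retrosynthetic overview**
1. Target 32 is opened at the C9 ketone and C15 acetate (redox and acylation), at ring D (C15–C16, nickel-catalysed reductive cyclisation of an ynal) and at ring C (Diels–Alder reaction of the C8=C14 2-methylene aldehyde 21 with the 1-silyloxy dienyne 24, which supplies C9, C11, C12, C13, C16 and C17).
2. Removing the C18 methyl (lactone enolate methylation) leaves the cis-fused lactone 17, which is disconnected at C5–C10.
3. The feature on which the plan rests: C10, the methyl carbinol of ring A, is bonded to C5, and C5 is β to the lactone carbonyl C19 through C4. Ring A (C1–C2–C3–C4–C5–C10) therefore closes when a C10 α-silyloxy radical, made by hydrogen-atom transfer to a silyl enol ether, adds to the butenolide 16 that carries the chain on C4.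
4. Butenolide 16 comes from the (R)-γ-lactone 10 (asymmetric hydrogenation of a γ-keto ester) by selenenylation, alkylation with iodide 4 and selenoxide elimination. The C6 arm is carried as a dioxane-masked C15 aldehyde.
5. Order of ring formation: γ-lactone (as butenolide), then ring A, then ring C, then ring D.

Key step: step 8

Remarks on the chemistry:
- ent-Kaurane numbering is used for all intermediates: ring A is C1–C5 and C10; C19 is the lactone carbonyl on C4, joined through oxygen to C6; C7 links C6 to C8; C8, C9 and C11–C16 form the bicyclo[3.2.1]octane; C17 is the exo-methylene; C18 is on C4 and C20 on C10. "Lactone core" means the ring A/γ-lactone unit of 19 with its C10 silyl ether, bonded through C6.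
- Assumption 1: the facial sense of the Ru–BINAP hydrogenation of the γ-keto ester is taken to parallel that of β-keto esters, so (R)-BINAP is written for the (R)-carbinol; if the sense is opposite, (S)-BINAP is used.
- Assumption 2: the (R)-prolinol-derived oxazaborolidinium is taken to deliver the diene to the Re face of C8 in 21; if its facial sense on this substrate is the reverse, the (S)-prolinol-derived catalyst is used.

**Route**

Step 1
Reactants: 1 5-chloropentan-2-one
Product: 3 tert-butyl[(5-chloropent-1-en-2-yl)oxy]dimethylsilane, via lithium enolate 2 (not isolated)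
Conditions: LiN(i-Pr)2, THF, −78 °C; then TBSOTf, −78 → 0 °C
Reagents that add atoms: tert-butyldimethylsilyl trifluoromethanesulfonate, CC(C)(C)[Si](C)(C)OS(=O)(=O)C(F)(F)F
Why: Kinetic deprotonation of the methyl ketone by the hindered amide base gives the terminal enolate, which is O-silylated at low temperature before it can equilibrate or displace the chloride (kinetic silyl enol ether formation).

Step 2
Reactants: 3 tert-butyl[(5-chloropent-1-en-2-yl)oxy]dimethylsilane
Product: 4 tert-butyl[(5-iodopent-1-en-2-yl)oxy]dimethylsilane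
Conditions: NaI, NaHCO3 (cat.), acetone, reflux
Reagents that add atoms: sodium iodide, [Na+].[I-]
Why: Finkelstein exchange at the primary chloride is driven by precipitation of NaCl, and the neutral medium should leave the silyl enol ether intact.

Step 3
Reactants: 5 2-(2-bromoethyl)-1,3-dioxane; 6 methyl 4-chloro-4-oxobutanoate
Product: 8 methyl 6-(1,3-dioxan-2-yl)-4-oxohexanoate, via Grignard reagent 7 (not isolated)
Conditions: Mg, THF, 25 °C; then 6, Fe(acac)3 (3 mol %), THF, −78 °C
Reagents that add atoms: none
Why: Iron-catalysed acylation of the Grignard reagent by the acid chloride is much faster than its addition to the ester or to the ketone formed, so the γ-keto ester should arise without over-addition.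

Step 4
Reactants: 8 methyl 6-(1,3-dioxan-2-yl)-4-oxohexanoate
Product: 10 (5R)-5-[2-(1,3-dioxan-2-yl)ethyl]oxolan-2-one, via hydroxy ester 9 (not isolated)
Conditions: H2 (100 atm), RuCl2[(R)-BINAP](dmf)n (0.5 mol %), EtOH, 30 °C; then AcOH (cat.), toluene, 80 °C
Reagents that add atoms: none
Why: In this Noyori asymmetric hydrogenation the ester carbonyl chelates ruthenium together with the ketone and the BINAP ligand selects the ketone face, which sets C6 as R, and the γ-hydroxy ester then lactonises.

Step 5
Reactants: 10 (5R)-5-[2-(1,3-dioxan-2-yl)ethyl]oxolan-2-one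
Product: 12 (5R)-5-[2-(1,3-dioxan-2-yl)ethyl]-3-(phenylselanyl)oxolan-2-one (C4 epimers), via lithium enolate 11 (not isolated)
Conditions: LiN(i-Pr)2, THF, −78 °C; then PhSeBr, −78 °C
Reagents that add atoms: benzeneselenenyl bromide, Br[Se]c1ccccc1
Why: Electrophilic selenenylation of the lactone enolate puts selenium on C4 before the oxidant-sensitive enol ether is present, and both C4 epimers are usable because this centre becomes quaternary and then sp2.

Step 6
Reactants: 12 (5R)-5-[2-(1,3-dioxan-2-yl)ethyl]-3-(phenylselanyl)oxolan-2-one; 4 tert-butyl[(5-iodopent-1-en-2-yl)oxy]dimethylsilane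
Product: 14 (5R)-3-{4-[(tert-butyldimethylsilyl)oxy]pent-4-en-1-yl}-5-[2-(1,3-dioxan-2-yl)ethyl]-3-(phenylselanyl)oxolan-2-one (C4 epimers), via lithium enolate 13 (not isolated)
Conditions: LiN(i-Pr)2, THF, −78 °C; then 4, DMPU, −78 → −20 °C
Reagents that add atoms: none
Why: The selenium-stabilised enolate is alkylated by the unhindered primary iodide (SN2), over-alkylation is excluded because C4 becomes quaternary, and the silyl enol ether is inert to the amide base.

Step 7
Reactants: 14 (5R)-3-{4-[(tert-butyldimethylsilyl)oxy]pent-4-en-1-yl}-5-[2-(1,3-dioxan-2-yl)ethyl]-3-(phenylselanyl)oxolan-2-one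
Product: 16 (5R)-3-{4-[(tert-butyldimethylsilyl)oxy]pent-4-en-1-yl}-5-[2-(1,3-dioxan-2-yl)ethyl]furan-2(5H)-one, via selenoxide 15 (not isolated)
Conditions: NaIO4, pyridine, THF/MeOH/H2O, 0 → 25 °C
Reagents that add atoms: none
Why: Periodate oxidises selenium chemoselectively and the selenoxide undergoes syn-elimination toward the ring C5–H to the conjugated endocyclic butenolide at room temperature, conditions that should spare the silyl enol ether, the acetal and the C6 stereocentre.

Step 8
Reactants: 16 (5R)-3-{4-[(tert-butyldimethylsilyl)oxy]pent-4-en-1-yl}-5-[2-(1,3-dioxan-2-yl)ethyl]furan-2(5H)-one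
Product: 17 (3R,3aS,4R,7aR)-4-[(tert-butyldimethylsilyl)oxy]-3-[2-(1,3-dioxan-2-yl)ethyl]-4-methylhexahydro-2-benzofuran-1(3H)-one (cis-fused; C10 methyl cis to C19)
Conditions: Fe(acac)3 (30 mol %), PhSiH3 (2.5 equiv), Na2HPO4 (1 equiv), EtOH (0.01 M), 60 °C
Reagents that add atoms: none
Why: An iron hydride formed from trivalent iron and PhSiH3 transfers a hydrogen atom to the terminal CH2 (C20) of the silyl enol ether, the only electron-rich 1,1-disubstituted alkene in 16, and leaves the nucleophilic tertiary α-silyloxy radical at C10. This radical adds to the electrophilic β-carbon C5 of the butenolide in a 6-endo-trig Giese cyclisation that closes ring A (the tether is on the α-carbon C4, and the 5-exo alternative at C4 is polarity-mismatched and would create a spiro quaternary centre); the C4 α-acyl radical is then reduced by divalent iron and the enolate protonated by ethanol, the closest known reaction being the Fe(acac)3/PhSiH3 reductive coupling of silyl enol ether donors with unsaturated carbonyl acceptors, run here intramolecularly. C5 is controlled by the resident C6 stereocentre, the radical entering the butenolide face anti to the C7 arm as in conjugate additions to 5-substituted butenolides. C10 is set in a chair-like transition state in which the silyloxy group is expected to take the outward pseudo-equatorial site, away from the lactone ring and its carbonyl dipole, so that the new methyl is axial and cis to C19. C4 is protonated on the convex face to give the cis-fused lactone, and this centre is renewed in step 9 in any case. The step needs 6-endo regioselectivity and control at C5 and C10; polarity matching and the C6 substituent secure the first two, whereas the C10 preference is the least secure element and is covered by a fallback.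

Step 9
Reactants: 17 (3R,3aS,4R,7aR)-4-[(tert-butyldimethylsilyl)oxy]-3-[2-(1,3-dioxan-2-yl)ethyl]-4-methylhexahydro-2-benzofuran-1(3H)-one
Product: 19 (3R,3aS,4R,7aR)-4-[(tert-butyldimethylsilyl)oxy]-3-[2-(1,3-dioxan-2-yl)ethyl]-4,7a-dimethylhexahydro-2-benzofuran-1(3H)-one, via lithium enolate 18 (not isolated)
Conditions: LiN(i-Pr)2, THF, −78 °C; then MeI, DMPU, −78 → −30 °C
Reagents that add atoms: iodomethane, CI
Why: In this enolate alkylation methyl iodide should approach C4 on the convex face, anti to the fully substituted C10 on the neighbouring C5, which gives the cis-fused quaternary centre with C18 cis to H5.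

Step 10
Reactants: 19 (3R,3aS,4R,7aR)-4-[(tert-butyldimethylsilyl)oxy]-3-[2-(1,3-dioxan-2-yl)ethyl]-4,7a-dimethylhexahydro-2-benzofuran-1(3H)-one
Product: 20 3-(lactone core)propanal (C15 aldehyde)
Conditions: 2 M aq. HCl, THF, 25 → 40 °C
Reagents that add atoms: water, O
Why: Acid hydrolysis of the 1,3-dioxane releases the C15 aldehyde, while the tertiary silyl ether and the lactone are expected to tolerate dilute aqueous acid.

Step 11
Reactants: 20 3-(lactone core)propanal
Product: 21 2-methylidene-3-(lactone core)propanal
Conditions: 37 % aq. HCHO, pyrrolidine (10 mol %), EtCO2H (10 mol %), i-PrOH, 45 °C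
Reagents that add atoms: formaldehyde, C=O
Why: Organocatalytic α-methylenation (enamine Mannich reaction with formaldehyde, then elimination of the amine) converts the α-unbranched aldehyde into the 2-methylene aldehyde and introduces C14.

Step 12
Reactants: 22 glutaconaldehyde potassium salt
Product: 23 (2E,4E)-5-[(tert-butyldimethylsilyl)oxy]penta-2,4-dienal
Conditions: TBSCl, DMF, 0 → 25 °C
Reagents that add atoms: tert-butyldimethylsilyl chloride, CC(C)(C)[Si](C)(C)Cl
Why: The delocalised all-trans enolate is silylated on oxygen, which should give the (E,E)-silyloxy dienal directly.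

Step 13
Reactants: 23 (2E,4E)-5-[(tert-butyldimethylsilyl)oxy]penta-2,4-dienal
Product: 24 tert-butyl[(1E,3E)-hexa-1,3-dien-5-yn-1-yloxy]dimethylsilane
Conditions: TMSCHN2, LiN(i-Pr)2, THF, −78 °C; then 23, −78 → 25 °C
Reagents that add atoms: (trimethylsilyl)diazomethane, C[Si](C)(C)C=[N+]=[N-]
Why: In this Colvin homologation the lithiated silyl diazomethane adds to the aldehyde, loss of silanolate and N2 gives an alkylidene carbene, and a 1,2-hydrogen shift yields the terminal alkyne under aprotic conditions that should not cleave the dienol ether.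

Step 14
Reactants: 21 2-methylidene-3-(lactone core)propanal; 24 tert-butyl[(1E,3E)-hexa-1,3-dien-5-yn-1-yloxy]dimethylsilane
Product: 25 2-[(tert-butyldimethylsilyl)oxy]-5-ethynyl-1-[(lactone core)methyl]cyclohex-3-ene-1-carbaldehyde (ring C; formyl on C8, silyloxy on C9 and ethynyl on C13 all cis; C8 as in the target)
Conditions: (R)-o-tolyl oxazaborolidine (from (R)-α,α-diphenylprolinol)·Tf2NH (20 mol %), CH2Cl2, −78 → −40 °C
Reagents that add atoms: none
Why: In this catalytic enantioselective Diels–Alder reaction of a 2-substituted acrolein the N-protonated oxazaborolidine binds the formyl group and screens one face of C8=C14, the oxygen donor directs the diene terminus C9 to the α-carbon C8 and C13 to C14, and the formyl-endo transition state of the (E,E)-diene places CHO, O9 and the ethynyl group cis, so that the catalyst rather than the remote lactone stereocentres fixes C8.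

Step 15
Reactants: 25 2-[(tert-butyldimethylsilyl)oxy]-5-ethynyl-1-[(lactone core)methyl]cyclohex-3-ene-1-carbaldehyde
Product: 27 2-[(tert-butyldimethylsilyl)oxy]-1-[(lactone core)methyl]-6-methylidenebicyclo[3.2.1]oct-3-en-7-ol (ring D closed; C15 epimers), via triethylsilyl ether 26 (not isolated)
Conditions: Ni(cod)2 (20 mol %), PBu3 (40 mol %), Et3SiH, THF, 25 °C; then PPTS, MeOH, 0 °C
Reagents that add atoms: none
Why: In this nickel-catalysed reductive cyclisation of an ynal, zerovalent nickel couples the aldehyde and the alkyne to an oxanickelacycle (C15–C16 bond, 5-exo mode), Et3SiH then delivers the silyl ether of the exocyclic allylic alcohol, which methanolysis frees, and the C15 configuration (oxygen probably exo) is irrelevant because step 16 erases it.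

Step 16
Reactants: 27 2-[(tert-butyldimethylsilyl)oxy]-1-[(lactone core)methyl]-6-methylidenebicyclo[3.2.1]oct-3-en-7-ol
Product: 28 2-[(tert-butyldimethylsilyl)oxy]-1-[(lactone core)methyl]-6-methylidenebicyclo[3.2.1]oct-3-en-7-one (C15 ketone)
Conditions: Dess–Martin periodinane, CH2Cl2, 0 → 25 °C
Reagents that add atoms: none
Why: Dess–Martin oxidation of the only free hydroxyl converges both C15 epimers on the α-methylene cyclopentanone.

Step 17
Reactants: 28 2-[(tert-butyldimethylsilyl)oxy]-1-[(lactone core)methyl]-6-methylidenebicyclo[3.2.1]oct-3-en-7-one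
Product: 29 the C15 endo alcohol (hydroxyl syn to the C9–C11–C12 bridge, as in the target)
Conditions: NaBH4, CeCl3·7H2O, MeOH, −78 → −40 °C
Reagents that add atoms: none
Why: In this Luche 1,2-reduction hydride should add to C15 from the exo face (the side of the one-carbon bridge C14) because the endo face is screened by C11 and the C9 silyloxy group, so the hydroxyl ends endo, while cerium suppresses conjugate reduction and the lactone is not touched.

Step 18
Reactants: 29 the C15 endo alcohol
Product: 30 the C15 acetate (C9 and C10 still silylated)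
Conditions: Ac2O, DMAP, Et3N, CH2Cl2, 25 °C
Reagents that add atoms: acetic anhydride, CC(=O)OC(C)=O
Why: DMAP-catalysed acylation of the only free hydroxyl installs the C15 acetate.

Step 19
Reactants: 30 the C15 acetate
Product: 31 the C9,C10-diol (C15 acetate retained)
Conditions: HF·pyridine, pyridine, THF, 0 → 25 °C
Reagents that add atoms: none
Why: Fluoride cleaves the allylic C9 and the tertiary C10 silyl ethers, and the buffered, weakly acidic medium is chosen to leave the acetate, lactone and exo-methylene intact and to avoid base-induced acetyl migration to the syn C9 hydroxyl.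

Step 20
Reactants: 31 the C9,C10-diol
Product: 32 CNP0172716.1
Conditions: Dess–Martin periodinane, CH2Cl2, 0 → 25 °C
Reagents that add atoms: none
Why: Dess–Martin oxidation of the allylic C9 alcohol gives the enone, the tertiary C10 alcohol cannot be oxidised, and C8 bears no hydrogen so the β-acetoxy ketone cannot eliminate.

**Compound list**
1 | 5-chloropentan-2-one | CC(=O)CCCCl | starting material
2 | lithium 5-chloropent-1-en-2-olate | [Li]OC(=C)CCCCl | intermediate
3 | tert-butyl[(5-chloropent-1-en-2-yl)oxy]dimethylsilane | C=C(O[Si](C)(C)C(C)(C)C)CCCCl | intermediate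
4 | tert-butyl[(5-iodopent-1-en-2-yl)oxy]dimethylsilane | C=C(O[Si](C)(C)C(C)(C)C)CCCI | intermediate
5 | 2-(2-bromoethyl)-1,3-dioxane | BrCCC1OCCCO1 | starting material
6 | methyl 4-chloro-4-oxobutanoate | COC(=O)CCC(=O)Cl | starting material
7 | [2-(1,3-dioxan-2-yl)ethyl]magnesium bromide | Br[Mg]CCC1OCCCO1 | intermediate
8 | methyl 6-(1,3-dioxan-2-yl)-4-oxohexanoate | COC(=O)CCC(=O)CCC1OCCCO1 | intermediate
9 | methyl (4R)-6-(1,3-dioxan-2-yl)-4-hydroxyhexanoate | COC(=O)CC[C@H](O)CCC1OCCCO1 | intermediate
10 | (5R)-5-[2-(1,3-dioxan-2-yl)ethyl]oxolan-2-one | O=C1CC[C@@H](CCC2OCCCO2)O1 | intermediate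
11 | lithium enolate of 10 | [Li]OC1=CC[C@@H](CCC2OCCCO2)O1 | intermediate
12 | (5R)-5-[2-(1,3-dioxan-2-yl)ethyl]-3-(phenylselanyl)oxolan-2-one (C4 epimers) | O=C1O[C@H](CCC2OCCCO2)CC1[Se]c1ccccc1 | intermediate
13 | lithium enolate of 12 | [Li]OC1=C([Se]c2ccccc2)C[C@@H](CCC3OCCCO3)O1 | intermediate
14 | (5R)-3-{4-[(tert-butyldimethylsilyl)oxy]pent-4-en-1-yl}-5-[2-(1,3-dioxan-2-yl)ethyl]-3-(phenylselanyl)oxolan-2-one (C4 epimers) | C=C(O[Si](C)(C)C(C)(C)C)CCCC1([Se]c2ccccc2)C[C@@H](CCC3OCCCO3)OC1=O | intermediate
15 | selenoxide of 14 | C=C(O[Si](C)(C)C(C)(C)C)CCCC1([Se](=O)c2ccccc2)C[C@@H](CCC3OCCCO3)OC1=O | intermediate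
16 | (5R)-3-{4-[(tert-butyldimethylsilyl)oxy]pent-4-en-1-yl}-5-[2-(1,3-dioxan-2-yl)ethyl]furan-2(5H)-one | C=C(O[Si](C)(C)C(C)(C)C)CCCC1=C[C@@H](CCC2OCCCO2)OC1=O | intermediate
17 | (3R,3aS,4R,7aR)-4-[(tert-butyldimethylsilyl)oxy]-3-[2-(1,3-dioxan-2-yl)ethyl]-4-methylhexahydro-2-benzofuran-1(3H)-one | C1COC(CC[C@H]2OC(=O)[C@@H]3CCC[C@@](C)(O[Si](C)(C)C(C)(C)C)[C@H]23)OC1 | intermediate
18 | lithium enolate of 17 | [Li]OC1=C2CCC[C@@](C)(O[Si](C)(C)C(C)(C)C)[C@@H]2[C@@H](CCC3OCCCO3)O1 | intermediate
19 | (3R,3aS,4R,7aR)-4-[(tert-butyldimethylsilyl)oxy]-3-[2-(1,3-dioxan-2-yl)ethyl]-4,7a-dimethylhexahydro-2-benzofuran-1(3H)-one | C1COC(CC[C@H]2OC(=O)[C@]3(C)CCC[C@@](C)(O[Si](C)(C)C(C)(C)C)[C@H]23)OC1 | intermediate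
20 | 3-(lactone core)propanal | O=CCC[C@H]1OC(=O)[C@]2(C)CCC[C@@](C)(O[Si](C)(C)C(C)(C)C)[C@H]12 | intermediate
21 | 2-methylidene-3-(lactone core)propanal | C=C(C=O)C[C@H]1OC(=O)[C@]2(C)CCC[C@@](C)(O[Si](C)(C)C(C)(C)C)[C@H]12 | intermediate
22 | glutaconaldehyde potassium salt | [K+].[O-]/C=C/C=C/C=O | starting material
23 | (2E,4E)-5-[(tert-butyldimethylsilyl)oxy]penta-2,4-dienal | O=C/C=C/C=C/O[Si](C)(C)C(C)(C)C | intermediate
24 | tert-butyl[(1E,3E)-hexa-1,3-dien-5-yn-1-yloxy]dimethylsilane | C#C/C=C/C=C/O[Si](C)(C)C(C)(C)C | intermediate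
25 | ring C cycloadduct (formyl, C9 silyloxy and C13 ethynyl cis) | C#C[C@@H]1C=C[C@H](O[Si](C)(C)C(C)(C)C)[C@@](C=O)(C[C@H]2OC(=O)[C@]3(C)CCC[C@@](C)(O[Si](C)(C)C(C)(C)C)[C@H]23)C1 | intermediate
26 | C15 triethylsilyl ether of 27 (C15 epimers) | C=C1[C@@H]2C=C[C@H](O[Si](C)(C)C(C)(C)C)[C@@](C[C@H]3OC(=O)[C@]4(C)CCC[C@@](C)(O[Si](C)(C)C(C)(C)C)[C@H]34)(C2)C1O[Si](CC)(CC)CC | intermediate
27 | C15 allylic alcohol (C15 epimers) | C=C1[C@@H]2C=C[C@H](O[Si](C)(C)C(C)(C)C)[C@@](C[C@H]3OC(=O)[C@]4(C)CCC[C@@](C)(O[Si](C)(C)C(C)(C)C)[C@H]34)(C2)C1O | intermediate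
28 | C15 ketone (α-methylene cyclopentanone) | C=C1[C@@H]2C=C[C@H](O[Si](C)(C)C(C)(C)C)[C@@](C[C@H]3OC(=O)[C@]4(C)CCC[C@@](C)(O[Si](C)(C)C(C)(C)C)[C@H]34)(C2)C1=O | intermediate
29 | C15 endo alcohol | C=C1[C@@H]2C=C[C@H](O[Si](C)(C)C(C)(C)C)[C@@](C[C@H]3OC(=O)[C@]4(C)CCC[C@@](C)(O[Si](C)(C)C(C)(C)C)[C@H]34)(C2)[C@@H]1O | intermediate
30 | C15 acetate, C9 and C10 silyl ethers | C=C1[C@@H]2C=C[C@H](O[Si](C)(C)C(C)(C)C)[C@@](C[C@H]3OC(=O)[C@]4(C)CCC[C@@](C)(O[Si](C)(C)C(C)(C)C)[C@H]34)(C2)[C@@H]1OC(C)=O | intermediate
31 | C9,C10-diol with C15 acetate | C=C1[C@@H]2C=C[C@H](O)[C@@](C[C@H]3OC(=O)[C@]4(C)CCC[C@@](C)(O)[C@H]34)(C2)[C@@H]1OC(C)=O | intermediate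
32 | CNP0172716.1 | C=C1[C@@H]2C=CC(=O)[C@@](C[C@H]3OC(=O)[C@]4(C)CCC[C@@](C)(O)[C@H]34)(C2)[C@@H]1OC(C)=O | target

**Step count**
Total: 20 steps. Longest linear sequence: 16 steps (steps 3–11 and 14–20); iodide 4 (steps 1–2) and dienyne 24 (steps 12–13) are made in side branches.

**Steps most likely to fail**

1. Step 8. The C10 radical may add with the silyloxy group in the inward (axial) position and give the C10 epimer, or it may be reduced before it cyclises, or the enol ether may be solvolysed. Fallback, from 16: buffered fluoride (TBAF, AcOH, THF, 0 °C) cleaves the silyl enol ether to (5R)-5-[2-(1,3-dioxan-2-yl)ethyl]-3-(4-oxopentyl)furan-2(5H)-one F1. A ketyl–olefin cyclisation (SmI2, HMPA, t-BuOH, THF, −78 °C) then forms the same C5–C10 bond. The bulky samarium-bound ketyl oxygen should sit outward and the attack should again come anti to the C7 arm, giving the C10 tertiary alcohol of the cis-fused lactone F2. Silylation (TBSOTf, 2,6-lutidine, CH2Cl2) returns to the route at 17.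

2. Step 14. The chiral Lewis acid may discriminate the two faces of C8 poorly (the lactone stereocentres are too remote to help), endo selectivity may erode, or the acidic catalyst may desilylate the dienol ether before it adds. Fallback, from 21, using auxiliary control in place of catalyst control: condensation with enantiopure anti-pentane-2,4-diol (PPTS, benzene, reflux) gives the chiral 4,6-dimethyl-1,3-dioxane acetal of 21 F3. Ionisation with catalytic TMSOTf at −78 °C generates the vinyl oxocarbenium ion, one C8 face of which is blocked by the auxiliary, and cationic cycloaddition with 24 gives the cycloadduct acetal F4. The diol enantiomer is chosen for Re-face attack. Mild aqueous acid releases the aldehyde and the route is rejoined at 25. This cycloaddition may be stepwise with an oxygenated diene, so cis geometry is less assured than in the main route.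

3. Step 15. The terminal alkyne may oligomerise at nickel, or the hindered aldehyde on the quaternary C8 may fail to enter the oxanickelacycle because of the strain of the forming bicyclo[3.2.1]octene. Fallback, from 25: a radical closure of the same C15–C16 bond (SmI2, HMPA, t-BuOH, THF, −78 → 0 °C), in which the aldehyde ketyl adds 5-exo-dig to the alkyne and the vinyl radical is reduced and protonated. This gives 27 directly, again as C15 epimers that step 16 converges, so the route is rejoined at 27.

**Further compounds**
F1 | step 8 | (5R)-5-[2-(1,3-dioxan-2-yl)ethyl]-3-(4-oxopentyl)furan-2(5H)-one | CC(=O)CCCC1=C[C@@H](CCC2OCCCO2)OC1=O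
F2 | step 8 | (3R,3aS,4R,7aR)-3-[2-(1,3-dioxan-2-yl)ethyl]-4-hydroxy-4-methylhexahydro-2-benzofuran-1(3H)-one | C1COC(CC[C@H]2OC(=O)[C@@H]3CCC[C@@](C)(O)[C@H]23)OC1
F3 | step 14 | trans-4,6-dimethyl-1,3-dioxane acetal of 21 (diol stereocentres left unspecified in the SMILES of F3 and F4) | C=C(C[C@H]1OC(=O)[C@]2(C)CCC[C@@](C)(O[Si](C)(C)C(C)(C)C)[C@H]12)C1OC(C)CC(C)O1
F4 | step 14 | trans-4,6-dimethyl-1,3-dioxane acetal of 25 | C#C[C@@H]1C=C[C@H](O[Si](C)(C)C(C)(C)C)[C@@](C2OC(C)CC(C)O2)(C[C@H]3OC(=O)[C@]4(C)CCC[C@@](C)(O[Si](C)(C)C(C)(C)C)[C@H]34)C1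
F0 | step 15 | none | none
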